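**Retrosynthetic overview**

1. Target 21 ← selective hydrolysis of the side-chain methyl ester of tropone diester 20.
2. Tropone ring (made last) ← formal [3+4] annulation of a rhodium vinylcarbenoid (from 16) with the lactone-derived silyloxy diene 13, then dehydrogenation. The key bond is C5–C6: the carbenoid carbon is the α-carbon of a β-keto ester (normally a donor) used as an acceptor, and it joins the donor terminus of an ester dienolate ether.
3. Diene 13 ← spiro-γ-lactone 12 ← spiro-epoxide 9 + pentenoate dienolate (bond C3–C3a; the epoxide CH2 is an acceptor at a carbon that is a donor in carbonyl chemistry).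
4. Epoxide 9 ← exocyclic alkene 7 ← ketone 6 ← (S)-carvone by α'-methylation, Michael addition, alkene hydration and hydrogenation.
5. Ring order: cyclohexane (chiral pool) → spiro five-membered O-ring (as lactone) → seven-membered ring.

Assumption: the target is the free hydroxy acid as drawn; cyclohexane positions are numbered as in ketone 6 (C1 quaternary, C2 carbonyl/spiro, C3 CHMe, C6 CH bearing the oxygenated isopropyl group) and tropone positions as in cyclohepta[b]furan (C3, C3a, C4–C8, C8a).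

**Route**

Step 1
Reactants: 1 (S)-(+)-carvone
Product: 2 (5S)-2,6-dimethyl-5-(prop-1-en-2-yl)cyclohex-2-en-1-one (C6 epimer mixture)
Conditions: LiN(iPr)2, THF, −78 °C; MeI, −78 → 0 °C
Reagents that add atoms: iodomethane, CI
Why: Kinetic α'-deprotonation gives the cross-conjugated lithium dienolate, which is C-methylated (enolate alkylation); the C6 ratio is irrelevant because C6 is re-enolised in step 2.

Step 2
Reactants: 2 6-methylcarvone; 3 methyl acrylate
Product: 4 methyl 3-[(1R,6R)-1,3-dimethyl-2-oxo-6-(prop-1-en-2-yl)cyclohex-3-en-1-yl]propanoate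
Conditions: LiN(iPr)2, THF, −78 °C; 3, −78 °C, 20 min; AcOH quench at −78 °C
Reagents that add atoms: none
Why: Kinetic Michael addition of the tetrasubstituted enolate; the acrylate approaches anti to the adjacent isopropenyl group, so the chain ends trans and the methyl cis to it (sets C1), and the cold quench is meant to stop before a second, ring-forming Michael addition.

Step 3
Reactants: 4 keto ester
Product: 5 methyl 3-[(1R,6S)-6-(2-hydroxypropan-2-yl)-1,3-dimethyl-2-oxocyclohex-3-en-1-yl]propanoate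
Conditions: Co(acac)2 (20 mol %), PhSiH3, O2 (1 atm), THF, rt
Reagents that add atoms: dioxygen, O=O
Why: Mukaiyama hydration (cobalt-hydride hydrogen-atom transfer, O2 trapping) is Markovnikov and selects the electron-rich 1,1-disubstituted alkene over the conjugated trisubstituted enone alkene.

Step 4
Reactants: 5 hydroxy enone
Product: 6 methyl 3-[(1R,3R,6S)-6-(2-hydroxypropan-2-yl)-1,3-dimethyl-2-oxocyclohexyl]propanoate
Conditions: H2 (1 atm), Pd/C (5 %), EtOAc, rt
Reagents that add atoms: none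
Why: Heterogeneous syn-hydrogenation of the enone alkene from the face opposite the pseudo-axial C1 methyl and the hydroxyisopropyl group gives the 1,3-cis-dimethyl ketone (sets C3).

Step 5
Reactants: 6 ketone
Product: 7 methyl 3-[(1R,3R,6S)-6-(2-hydroxypropan-2-yl)-1,3-dimethyl-2-methylidenecyclohexyl]propanoate
Conditions: Zn, CH2Br2, TiCl4, THF, 0 °C (aged reagent); then 6, CH2Cl2, rt
Reagents that add atoms: dibromomethane, BrCBr
Why: Takai–Lombardo methylenation is non-basic, so the hindered and epimerisable ketone is converted without loss of the C3 configuration and the ester is left alone.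

Step 6
Reactants: 7 exocyclic alkene
Product: 9 methyl 3-[(3S,4R,5S,8R)-4,8-dimethyl-5-[2-(trimethylsilyloxy)propan-2-yl]-1-oxaspiro[2.5]octan-4-yl]propanoate, via hydroxy epoxide 8 (not isolated)
Conditions: dimethyldioxirane, acetone, 0 °C; evaporate; N-(trimethylsilyl)imidazole, CH2Cl2, rt
Reagents that add atoms: dimethyldioxirane, CC1(C)OO1; 1-(trimethylsilyl)imidazole, C[Si](C)(C)n1ccnc1
Why: Dioxirane epoxidation from the face anti to the two flanking methyl groups and the hydroxyisopropyl group sets the spiro C–O bond, and neutral O-silylation follows at once so the cis-1,3 tertiary hydroxyl cannot open the epoxide.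

Step 7
Reactants: 9 silyl-protected spiro-epoxide; 10 methyl (2E)-pent-2-enoate
Product: 12 methyl 3-[(5S,6R,7S,10R)-6,10-dimethyl-2-oxo-3-[(1Z)-prop-1-en-1-yl]-7-[2-(trimethylsilyloxy)propan-2-yl]-1-oxaspiro[4.5]decan-6-yl]propanoate (C3 epimers), via hydroxy diester 11 (not isolated)
Conditions: 10, LiN(iPr)2, DMPU, THF, −78 °C; Et2AlCl; 9, −78 → −10 °C; sat. aq. NH4Cl; PPTS (cat.), PhMe, 50 °C
Reagents that add atoms: none
Why: Deconjugative α-alkylation of the ester dienolate by aluminium-assisted SN2 opening of the epoxide at its CH2 terminus (forms C3–C3a), then γ-lactonisation in preference to the six-membered alternative; no ring stereocentre is touched and the new alkene is Z from the kinetic dienolate geometry.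

Step 8
Reactants: 12 spiro-lactone
Product: 13 methyl 3-[(5S,6R,7S,10R)-6,10-dimethyl-3-[(1Z)-prop-1-en-1-yl]-2-(trimethylsilyloxy)-7-[2-(trimethylsilyloxy)propan-2-yl]-1-oxaspiro[4.5]dec-2-en-6-yl]propanoate
Conditions: LiN(SiMe3)2 (1.2 equiv), Me3SiCl, THF, −78 → 0 °C; pentane, filter under Ar, use directly
Reagents that add atoms: chlorotrimethylsilane, C[Si](C)(C)Cl
Why: The lactone α-hydrogen is both α-carbonyl and allylic, so it is removed selectively over the side-chain ester, and O-silylation gives the 2-silyloxy diene (ketene silyl acetal formation).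

Step 9
Reactants: 14 methyl 3-oxopentanoate
Product: 15 methyl 2-diazo-3-oxopentanoate
Conditions: 4-acetamidobenzenesulfonyl azide, Et3N, MeCN, 0 °C → rt
Reagents that add atoms: 4-acetamidobenzenesulfonyl azide, CC(=O)Nc1ccc(cc1)S(=O)(=O)N=[N+]=[N-]
Why: Regitz diazo transfer to the active methylene of the β-keto ester.

Step 10
Reactants: 15 diazo keto ester
Product: 16 methyl (3Z)-3-[(tert-butyldimethylsilyl)oxy]-2-diazopent-3-enoate
Conditions: t-BuMe2SiOTf, Et3N, CH2Cl2, 0 °C; aq. NaHCO3
Reagents that add atoms: tert-butyldimethylsilyl trifluoromethanesulfonate, CC(C)(C)[Si](C)(C)OS(=O)(=O)C(F)(F)F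
Why: Soft enolisation and O-silylation of the ketone give the Z silyl enol ether, i.e. the vinyldiazoacetate needed for the annulation.

Step 11
Reactants: 13 silyloxy diene; 16 vinyldiazoacetate
Product: 18 silyl-protected cycloheptadiene annulation product (C5/C8/C8a mixture), via divinylcyclopropane 17 (not isolated)
Conditions: Rh2(O2CCMe3)4 (1 mol %), pentane, reflux, slow addition of 16
Reagents that add atoms: none
Why: Davies-type formal [3+4] annulation (cyclopropanation of the cis-propenyl alkene by the electrophilic rhodium vinylcarbenoid, then divinylcyclopropane Cope rearrangement): the carbenoid carbon, normally the nucleophilic α-carbon of a β-keto ester, bonds to the nucleophilic diene terminus (C5–C6) and the vinyl terminus closes onto the ketene acetal carbon (C8–C8a); the new sp3 centres are erased in step 12.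

Step 12
Reactants: 18 annulation product
Product: 20 methyl (2S,2'R,3'S,6'R)-3'-(2-hydroxypropan-2-yl)-2'-(3-methoxy-3-oxopropyl)-2',5,6',8-tetramethyl-7-oxo-3,7-dihydrospiro[cyclohepta[b]furan-2,1'-cyclohexane]-6-carboxylate, via dienone ketal 19 (not isolated)
Conditions: DDQ, CH2Cl2, 0 °C → rt; Et3N; then 5 % aq. citric acid, THF, 0 °C
Reagents that add atoms: none
Why: DDQ abstracts hydride from the doubly allylic C5–H and the silyl enol ether collapses to dienone 19, whose β-silyloxy group is then lost by E1cB elimination to aromatise to the tropone (dehydrogenative aromatisation); mild acid removes the tertiary silyl ether.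

Step 13
Reactants: 20 tropone diester
Product: 21 3-[(2S,2'R,3'S,6'R)-3'-(2-hydroxypropan-2-yl)-6-(methoxycarbonyl)-2',5,6',8-tetramethyl-7-oxo-3,7-dihydrospiro[cyclohepta[b]furan-2,1'-cyclohexan]-2'-yl]propanoic acid
Conditions: Me3SnOH, 1,2-dichloroethane, 70 °C; 0.1 M aq. HCl wash
Reagents that add atoms: trimethyltin hydroxide, C[Sn](C)(C)O
Why: Me3SnOH hydrolyses the unhindered side-chain methyl ester selectively; the tropone ester is conjugated and flanked on both sides, and the neutral conditions spare the acid-labile tertiary vinylogous ester and the tertiary alcohol.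

**Compound list**

1 | (S)-(+)-carvone | CC1=CC[C@@H](CC1=O)C(C)=C | starting material
2 | (5S)-2,6-dimethyl-5-(prop-1-en-2-yl)cyclohex-2-en-1-one (C6 epimers) | O=C1C(C)=CC[C@H](C(C)=C)C1C | intermediate
3 | methyl acrylate | C=CC(=O)OC | starting material
4 | methyl 3-[(1R,6R)-1,3-dimethyl-2-oxo-6-(prop-1-en-2-yl)cyclohex-3-en-1-yl]propanoate | O=C1C(C)=CC[C@H](C(C)=C)[C@@]1(C)CCC(=O)OC | intermediate
5 | methyl 3-[(1R,6S)-6-(2-hydroxypropan-2-yl)-1,3-dimethyl-2-oxocyclohex-3-en-1-yl]propanoate | O=C1C(C)=CC[C@H](C(C)(C)O)[C@@]1(C)CCC(=O)OC | intermediate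
6 | methyl 3-[(1R,3R,6S)-6-(2-hydroxypropan-2-yl)-1,3-dimethyl-2-oxocyclohexyl]propanoate | O=C1[C@H](C)CC[C@H](C(C)(C)O)[C@@]1(C)CCC(=O)OC | intermediate
7 | methyl 3-[(1R,3R,6S)-6-(2-hydroxypropan-2-yl)-1,3-dimethyl-2-methylidenecyclohexyl]propanoate | C=C1[C@H](C)CC[C@H](C(C)(C)O)[C@@]1(C)CCC(=O)OC | intermediate
8 | methyl 3-[(3S,4R,5S,8R)-5-(2-hydroxypropan-2-yl)-4,8-dimethyl-1-oxaspiro[2.5]octan-4-yl]propanoate (not isolated) | C1O[C@]12[C@H](C)CC[C@H](C(C)(C)O)[C@@]2(C)CCC(=O)OC | intermediate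
9 | methyl 3-[(3S,4R,5S,8R)-4,8-dimethyl-5-[2-(trimethylsilyloxy)propan-2-yl]-1-oxaspiro[2.5]octan-4-yl]propanoate | C1O[C@]12[C@H](C)CC[C@H](C(C)(C)O[Si](C)(C)C)[C@@]2(C)CCC(=O)OC | intermediate
10 | methyl (2E)-pent-2-enoate | CC/C=C/C(=O)OC | starting material
11 | methyl (3Z)-2-{[(1S,2R,3S,6R)-1-hydroxy-2-(3-methoxy-3-oxopropyl)-2,6-dimethyl-3-[2-(trimethylsilyloxy)propan-2-yl]cyclohexyl]methyl}pent-3-enoate (not isolated) | C/C=C\C(C[C@]1(O)[C@H](C)CC[C@H](C(C)(C)O[Si](C)(C)C)[C@@]1(C)CCC(=O)OC)C(=O)OC | intermediate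
12 | methyl 3-[(5S,6R,7S,10R)-6,10-dimethyl-2-oxo-3-[(1Z)-prop-1-en-1-yl]-7-[2-(trimethylsilyloxy)propan-2-yl]-1-oxaspiro[4.5]decan-6-yl]propanoate (C3 epimers) | O=C1O[C@@]2(CC1/C=C\C)[C@H](C)CC[C@H](C(C)(C)O[Si](C)(C)C)[C@@]2(C)CCC(=O)OC | intermediate
13 | methyl 3-[(5S,6R,7S,10R)-6,10-dimethyl-3-[(1Z)-prop-1-en-1-yl]-2-(trimethylsilyloxy)-7-[2-(trimethylsilyloxy)propan-2-yl]-1-oxaspiro[4.5]dec-2-en-6-yl]propanoate | C/C=C\C1=C(O[Si](C)(C)C)O[C@@]2(C1)[C@H](C)CC[C@H](C(C)(C)O[Si](C)(C)C)[C@@]2(C)CCC(=O)OC | intermediate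
14 | methyl 3-oxopentanoate | CCC(=O)CC(=O)OC | starting material
15 | methyl 2-diazo-3-oxopentanoate | CCC(=O)C(=[N+]=[N-])C(=O)OC | intermediate
16 | methyl (3Z)-3-[(tert-butyldimethylsilyl)oxy]-2-diazopent-3-enoate | C/C=C(\O[Si](C)(C)C(C)(C)C)C(=[N+]=[N-])C(=O)OC | intermediate
17 | divinylcyclopropane: cyclopropane carrying CO2Me and the silyloxy-propenyl group on one carbon, methyl on the second and the silyloxy-dihydrofuran on the third (not isolated) | COC(=O)C1(C(O[Si](C)(C)C(C)(C)C)=CC)C(C)C1C1=C(O[Si](C)(C)C)O[C@@]2(C1)[C@H](C)CC[C@H](C(C)(C)O[Si](C)(C)C)[C@@]2(C)CCC(=O)OC | intermediate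
18 | methyl (2S,2'R,3'S,6'R)-7-[(tert-butyldimethylsilyl)oxy]-2'-(3-methoxy-3-oxopropyl)-2',5,6',8-tetramethyl-8a-(trimethylsilyloxy)-3'-[2-(trimethylsilyloxy)propan-2-yl]-3,5,8,8a-tetrahydrospiro[cyclohepta[b]furan-2,1'-cyclohexane]-6-carboxylate (mixture at C5, C8, C8a) | COC(=O)C1=C(O[Si](C)(C)C(C)(C)C)C(C)C2(O[Si](C)(C)C)O[C@@]3(CC2=CC1C)[C@H](C)CC[C@H](C(C)(C)O[Si](C)(C)C)[C@@]3(C)CCC(=O)OC | intermediate
19 | methyl (2S,2'R,3'S,6'R)-2'-(3-methoxy-3-oxopropyl)-2',5,6',8-tetramethyl-7-oxo-8a-(trimethylsilyloxy)-3'-[2-(trimethylsilyloxy)propan-2-yl]-3,7,8,8a-tetrahydrospiro[cyclohepta[b]furan-2,1'-cyclohexane]-6-carboxylate (not isolated) | O=C1C(C)C2(O[Si](C)(C)C)O[C@@]3(CC2=CC(C)=C1C(=O)OC)[C@H](C)CC[C@H](C(C)(C)O[Si](C)(C)C)[C@@]3(C)CCC(=O)OC | intermediate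
20 | methyl (2S,2'R,3'S,6'R)-3'-(2-hydroxypropan-2-yl)-2'-(3-methoxy-3-oxopropyl)-2',5,6',8-tetramethyl-7-oxo-3,7-dihydrospiro[cyclohepta[b]furan-2,1'-cyclohexane]-6-carboxylate | COC(=O)c1c(C)cc2c(c(C)c1=O)O[C@@]1(C2)[C@H](C)CC[C@H](C(C)(C)O)[C@@]1(C)CCC(=O)OC | intermediate
21 | 3-[(2S,2'R,3'S,6'R)-3'-(2-hydroxypropan-2-yl)-6-(methoxycarbonyl)-2',5,6',8-tetramethyl-7-oxo-3,7-dihydrospiro[cyclohepta[b]furan-2,1'-cyclohexan]-2'-yl]propanoic acid | COC(=O)c1c(C)cc2c(c(C)c1=O)O[C@@]1(C2)[C@H](C)CC[C@H](C(C)(C)O)[C@@]1(C)CCC(=O)O | target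

**Step count**

Total steps: 13. Longest linear sequence: 11 (steps 1–8, then 11–13); steps 9–10 are a two-step branch.

**Three steps most likely to fail**

Step 2. The ester enolate formed in the Michael addition can add back to the enone and give a bicyclo[2.2.2]octanone (a known outcome for carvone dienolates on warming). The fallback sets out from 2 and comes back at 4. The same enolate is alkylated with allyl bromide (SN2, anti to the isopropenyl group) to give the allyl enone F1. The monosubstituted alkene alone is hydroborated with disiamylborane to the alkylborane F2, which is oxidised (NaBO3) to the primary alcohol F3. Oxidation (TEMPO, PhI(OAc)2, MeCN/H2O) gives the acid F4, and esterification (Me3SiCHN2, MeOH) gives 4.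

Step 7. The neopentyl-type epoxide CH2 may resist the aluminium dienolate, or the epoxide may rearrange under the Lewis acid.

Step 11. The carbenoid may attack the tetrasubstituted ketene acetal end of 13 instead of the propenyl alkene, or 13 may not survive the addition. The fallback sets out from 12 and comes back at 17, so that the carbenoid only ever meets the cis-propenyl alkene. Lactone 12 is cyclopropanated with 16 (Rh2(O2CCMe3)4, pentane) to the vinylcyclopropyl lactone F5. The lactone is then converted into its ketene silyl acetal (LiN(SiMe3)2, Me3SiCl, THF, −78 °C), which is 17 and rearranges on warming to 18.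

**Further compounds**

F1 | step 2 | (5R,6R)-2,6-dimethyl-6-(prop-2-en-1-yl)-5-(prop-1-en-2-yl)cyclohex-2-en-1-one | O=C1C(C)=CC[C@H](C(C)=C)[C@@]1(C)CC=C
F2 | step 2 | (5R,6R)-6-{3-[bis(3-methylbutan-2-yl)boranyl]propyl}-2,6-dimethyl-5-(prop-1-en-2-yl)cyclohex-2-en-1-one | O=C1C(C)=CC[C@H](C(C)=C)[C@@]1(C)CCCB(C(C)C(C)C)C(C)C(C)C
F3 | step 2 | (5R,6R)-6-(3-hydroxypropyl)-2,6-dimethyl-5-(prop-1-en-2-yl)cyclohex-2-en-1-one | O=C1C(C)=CC[C@H](C(C)=C)[C@@]1(C)CCCO
F4 | step 2 | 3-[(1R,6R)-1,3-dimethyl-2-oxo-6-(prop-1-en-2-yl)cyclohex-3-en-1-yl]propanoic acid | O=C1C(C)=CC[C@H](C(C)=C)[C@@]1(C)CCC(=O)O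
F5 | step 11 | vinylcyclopropyl lactone: lactone 12 with its propenyl alkene cyclopropanated by the carbenoid carbon of 16 (that carbon carries CO2Me and the silyloxy-propenyl group) | COC(=O)C1(C(O[Si](C)(C)C(C)(C)C)=CC)C(C)C1C1C(=O)O[C@@]2(C1)[C@H](C)CC[C@H](C(C)(C)O[Si](C)(C)C)[C@@]2(C)CCC(=O)OC
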